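A direct plan would make the bis(benzyloxy)biphenyl dialdehyde A1 by a Suzuki coupling, extend both formyl groups by a double Wittig reaction with the keto phosphonium salt A2, hydrogenate to the bis-phenol A3, and only then add the second oxygen of each catechol by ortho-oxidation of both phenols before cleaving the methyl ethers.
Its weakest steps would be:
- the late double oxidation of phenol to catechol: on ring B both carbons ortho to the hydroxyl (C3' and C5') bear hydrogen, nothing in A3 would decide between them, and quinone chemistry would be run on the most advanced material;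
- the benzylation, debenzylation and re-oxidation detour, which would spend about five steps to reach catechols that 3,4-dioxygenated building blocks carry from the outset;
- the double Wittig olefination with an ylide bearing an enolisable ketone, which would have to succeed twice on one molecule with the base held just short of the salt.

**Plan of the new route**
The retrosynthesis removes the eight O-methyl groups and saturates back to the two chain C=C bonds of 17, then cuts the biaryl bond C5–C1' and the bond from C6' to its chain CH2 in one operation.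
This is possible because ring B bears aryl and alkyl on the neighbouring atoms C1' and C6' and its oxygens at C3' and C4' lie mirror-symmetrically to that bond: ring B is 4,5-dimethoxybenzyne, and either end of its triple bond may take either partner.
The partners, ring A boronate 12 and allylic chloride 14, both come from one alkenyl ketone 10 by cross-metathesis; each outer ring is thus joined to its chain first, ring A to its chain next, and rings A and B last, the second chain entering in the same step.
All four catechol oxygens are bought with eugenol and with the aryne precursor, so no phenol is oxidised, no benzyl group is put on and taken off, and no ylide with a ketone is needed.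

Key step: step 8

Remark on the chemistry: the target has no stereocentre and its biaryl axis, with one ortho substituent on each ring, rotates freely. The geometry of the C=C bonds in 11, 12, 14 and 17 is immaterial because step 9 saturates them. Compound 15 is taken to be a commercial aryne precursor.

**Step 1**
Reactants: 1 eugenol (2-methoxy-4-(prop-2-en-1-yl)phenol)
Product: 2 4-allyl-2-bromo-6-methoxyphenol
Conditions: NBS (1.0 equiv), i-Pr2NH (10 mol %), CH2Cl2, 0 °C, dark
Reagents that add atoms: N-bromosuccinimide, O=C1CCC(=O)N1Br
Why: Electrophilic aromatic bromination of a phenol, in which the para carbon bears the allyl group and one ortho carbon the methoxy group, so only the future C5 of ring A is open, and amine-mediated delivery of bromine to the phenol ring should be far faster than any reaction of the isolated terminal alkene in the dark.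

**Step 2**
Reactants: 2 4-allyl-2-bromo-6-methoxyphenol
Product: 3 5-allyl-1-bromo-2,3-dimethoxybenzene
Conditions: MeI (1.5 equiv), K2CO3, acetone, reflux
Reagents that add atoms: iodomethane, CI
Why: Williamson ether synthesis on the phenoxide, which caps the last free hydroxyl as a methyl ether that is cleaved together with all the others in the final step.

**Step 3**
Reactants: 4 oct-7-enoic acid
Product: 6 N-methoxy-N-methyloct-7-enamide, via acyl imidazolide 5 (not isolated)
Conditions: CDI (1.1 equiv), CH2Cl2, rt; then MeNH(OMe)·HCl (1.2 equiv), rt
Reagents that add atoms: N,O-dimethylhydroxylamine hydrochloride, CNOC.Cl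
Why: Activation of the acid as its acyl imidazolide followed by aminolysis is a standard Weinreb amide synthesis that leaves the terminal alkene untouched.

**Step 4**
Reactants: 6 N-methoxy-N-methyloct-7-enamide; 7 1,3-dimethoxybenzene
Product: 10 1-(2,6-dimethoxyphenyl)oct-7-en-1-one, via 2,6-dimethoxyphenyllithium 8 (not isolated), via lithium hemiaminal adduct 9 (not isolated)
Conditions: 7 (1.3 equiv), n-BuLi (1.2 equiv), THF, 0 °C to rt; then 6 (1.0 equiv), −78 to 0 °C; 1 M HCl
Reagents that add atoms: none
Why: Directed ortho-metalation of 7 occurs at the carbon between the two methoxy groups, and the Weinreb ketone synthesis stops at the chelated adduct 9 until the acid quench, so the di-ortho-substituted ketone forms without over-addition.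

**Step 5**
Reactants: 3 5-allyl-1-bromo-2,3-dimethoxybenzene; 10 1-(2,6-dimethoxyphenyl)oct-7-en-1-one
Product: 11 9-(3-bromo-4,5-dimethoxyphenyl)-1-(2,6-dimethoxyphenyl)non-7-en-1-one (mixture of alkene isomers)
Conditions: 3 (3.0 equiv), 10 (1.0 equiv), second-generation Grubbs catalyst RuCl2(=CHPh)(PCy3)(H2IMes) (3 mol %), 1,4-benzoquinone (10 mol %), CH2Cl2, 40 °C, Ar sweep
Reagents that add atoms: none
Why: Olefin cross-metathesis between two unhindered terminal alkenes is statistical, so an excess of the cheap allylarene 3 should carry ketone 10 into the cross product while ethene escapes, and 1,4-benzoquinone holds back ruthenium hydride-mediated migration of the allyl double bond.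

**Step 6**
Reactants: 11 9-(3-bromo-4,5-dimethoxyphenyl)-1-(2,6-dimethoxyphenyl)non-7-en-1-one
Product: 12 9-[3,4-dimethoxy-5-(4,4,5,5-tetramethyl-1,3,2-dioxaborolan-2-yl)phenyl]-1-(2,6-dimethoxyphenyl)non-7-en-1-one (mixture of alkene isomers)
Conditions: B2pin2 (1.2 equiv), Pd(dppf)Cl2 (3 mol %), KOAc (3 equiv), 1,4-dioxane, 85 °C
Reagents that add atoms: bis(pinacolato)diboron, CC1(C)OB(OC1(C)C)B1OC(C)(C)C(C)(C)O1
Why: Miyaura borylation with the weak acetate base tolerates the hindered ketone and the internal alkene and does not promote Suzuki homocoupling, and a shift of the C=C bond along the chain, should it occur, would be erased in step 9.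

**Step 7**
Reactants: 10 1-(2,6-dimethoxyphenyl)oct-7-en-1-one; 13 (Z)-1,4-dichlorobut-2-ene
Product: 14 9-chloro-1-(2,6-dimethoxyphenyl)non-7-en-1-one (expected mainly E)
Conditions: 13 (4 equiv), second-generation Grubbs catalyst RuCl2(=CHPh)(PCy3)(H2IMes) (3 mol %), CH2Cl2, 40 °C
Reagents that add atoms: none
Why: Olefin cross-metathesis of a terminal alkene with an excess of the symmetrical internal dichloride is a standard way to a primary allylic chloride, the other half of 13 leaving as allyl chloride.

**Step 8**
Reactants: 12 9-[3,4-dimethoxy-5-(4,4,5,5-tetramethyl-1,3,2-dioxaborolan-2-yl)phenyl]-1-(2,6-dimethoxyphenyl)non-7-en-1-one; 14 9-chloro-1-(2,6-dimethoxyphenyl)non-7-en-1-one; 15 4,5-dimethoxy-2-(trimethylsilyl)phenyl trifluoromethanesulfonate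
Product: 17 9,9'-(2,3,4',5'-tetramethoxybiphenyl-5,2'-diyl)bis[1-(2,6-dimethoxyphenyl)non-7-en-1-one] (mixture of alkene isomers), via 4,5-dimethoxybenzyne 16 (not isolated)
Conditions: 12 (1.0 equiv), 14 (1.5 equiv), 15 (1.6 equiv), Pd(dba)2 (5 mol %), dppe (5 mol %), CsF (4 equiv), MeCN, 40 °C
Reagents that add atoms: none
Why: Zerovalent palladium adds to allylic chloride 14 to give a 1-alkyl-π-allylpalladium chloride (divalent palladium), while fluoride strips the silyl group of 15 and triflate leaves to give aryne 16, which inserts into the allyl–palladium bond to give a 2-allylarylpalladium species; the fluoride-activated boronate 12 then transmetalates, and reductive elimination forms the C5–C1' bond and returns zerovalent palladium. The closest known reaction type is the palladium-catalysed three-component coupling of arynes from 2-silylaryl triflates with allylic chlorides and arylboron reagents to give 2-allylbiaryls. No ring is closed and no stereocentre is formed, and both alkene geometries are acceptable because step 9 removes them. The step needs three selectivities: the two ends of the aryne are equivalent because the methoxy groups at the future C3' and C4' lie mirror-symmetrically to the triple bond, so aryl and alkyl can only end up on C1' and C6'; the chain shields the substituted terminus of the π-allyl unit, so the linear C6'–CH2 bond should form; and aryne insertion must precede transmetalation, which the slow transfer of a pinacol boronate to an allylpalladium species and the high reactivity of the strained triple bond should secure. The hindered ketones, the internal alkene of 12 and the aryl ethers are inert to CsF and to palladium at 40 °C.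

**Step 9**
Reactants: 17 9,9'-(2,3,4',5'-tetramethoxybiphenyl-5,2'-diyl)bis[1-(2,6-dimethoxyphenyl)non-7-en-1-one]
Product: 18 9,9'-(2,3,4',5'-tetramethoxybiphenyl-5,2'-diyl)bis[1-(2,6-dimethoxyphenyl)nonan-1-one]
Conditions: H2 (1 atm), 10% Pd/C, EtOAc, rt
Reagents that add atoms: none
Why: Heterogeneous catalytic hydrogenation saturates both disubstituted alkenes whatever their geometry or position, while the twisted di-ortho-substituted aryl ketones and the aryl methyl ethers should be inert at one atmosphere in a neutral solvent.

**Step 10**
Reactants: 18 9,9'-(2,3,4',5'-tetramethoxybiphenyl-5,2'-diyl)bis[1-(2,6-dimethoxyphenyl)nonan-1-one]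
Product: 19 9,9'-(2,3,4',5'-tetrahydroxybiphenyl-5,2'-diyl)bis[1-(2,6-dihydroxyphenyl)nonan-1-one] (target)
Conditions: BBr3 (20 equiv), CH2Cl2, −78 °C to rt, Ar; then H2O, 0 °C
Reagents that add atoms: none
Why: In this Lewis-acid aryl methyl ether cleavage BBr3 binds each methoxy oxygen, helped by chelation at the two ketones, bromide removes the methyl groups by SN2, and hydrolysis of the aryl borates frees all eight hydroxyls, which is the usual unmasking of 2,6-dimethoxyphenyl ketones and veratrole units.

**Compound list**

1 | eugenol (2-methoxy-4-(prop-2-en-1-yl)phenol) | C=CCc1ccc(O)c(OC)c1 | starting material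
2 | 4-allyl-2-bromo-6-methoxyphenol | C=CCc1cc(Br)c(O)c(OC)c1 | intermediate
3 | 5-allyl-1-bromo-2,3-dimethoxybenzene | C=CCc1cc(Br)c(OC)c(OC)c1 | intermediate
4 | oct-7-enoic acid | OC(=O)CCCCCC=C | starting material
5 | 1-(1H-imidazol-1-yl)oct-7-en-1-one (acyl imidazolide, formed in situ) | C=CCCCCCC(=O)n1ccnc1 | intermediate
6 | N-methoxy-N-methyloct-7-enamide | CON(C)C(=O)CCCCCC=C | intermediate
7 | 1,3-dimethoxybenzene | COc1cccc(OC)c1 | starting material
8 | 2,6-dimethoxyphenyllithium (formed in situ) | [Li]c1c(OC)cccc1OC | intermediate
9 | lithium 1-(2,6-dimethoxyphenyl)-1-[methoxy(methyl)amino]oct-7-en-1-olate (racemic, formed in situ) | [Li+].[O-]C(CCCCCC=C)(N(C)OC)c1c(OC)cccc1OC | intermediate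
10 | 1-(2,6-dimethoxyphenyl)oct-7-en-1-one | C=CCCCCCC(=O)c1c(OC)cccc1OC | intermediate
11 | 9-(3-bromo-4,5-dimethoxyphenyl)-1-(2,6-dimethoxyphenyl)non-7-en-1-one (alkene isomers, geometry not specified) | COc1cccc(OC)c1C(=O)CCCCCC=CCc1cc(Br)c(OC)c(OC)c1 | intermediate
12 | 9-[3,4-dimethoxy-5-(4,4,5,5-tetramethyl-1,3,2-dioxaborolan-2-yl)phenyl]-1-(2,6-dimethoxyphenyl)non-7-en-1-one (alkene isomers, geometry not specified) | COc1cccc(OC)c1C(=O)CCCCCC=CCc1cc(OC)c(OC)c(c1)B1OC(C)(C)C(C)(C)O1 | intermediate
13 | (Z)-1,4-dichlorobut-2-ene | ClC/C=C\CCl | starting material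
14 | 9-chloro-1-(2,6-dimethoxyphenyl)non-7-en-1-one (E isomer drawn; the Z isomer is equally usable) | ClC/C=C/CCCCCC(=O)c1c(OC)cccc1OC | intermediate
15 | 4,5-dimethoxy-2-(trimethylsilyl)phenyl trifluoromethanesulfonate | COc1cc(OS(=O)(=O)C(F)(F)F)c(cc1OC)[Si](C)(C)C | starting material
16 | 4,5-dimethoxybenzyne (formed in situ) | COC1=CC#CC=C1OC | intermediate
17 | 9,9'-(2,3,4',5'-tetramethoxybiphenyl-5,2'-diyl)bis[1-(2,6-dimethoxyphenyl)non-7-en-1-one] (alkene isomers, geometry not specified) | COc1cccc(OC)c1C(=O)CCCCCC=CCc1cc(OC)c(OC)c(c1)-c1cc(OC)c(OC)cc1CC=CCCCCCC(=O)c1c(OC)cccc1OC | intermediate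
18 | 9,9'-(2,3,4',5'-tetramethoxybiphenyl-5,2'-diyl)bis[1-(2,6-dimethoxyphenyl)nonan-1-one] | COc1cccc(OC)c1C(=O)CCCCCCCCc1cc(OC)c(OC)c(c1)-c1cc(OC)c(OC)cc1CCCCCCCCC(=O)c1c(OC)cccc1OC | intermediate
19 | 9,9'-(2,3,4',5'-tetrahydroxybiphenyl-5,2'-diyl)bis[1-(2,6-dihydroxyphenyl)nonan-1-one] | O=C(CCCCCCCCc1cc(O)c(O)c(-c2cc(O)c(O)cc2CCCCCCCCC(=O)c2c(O)cccc2O)c1)c1c(O)cccc1O | target

**Step count**
Total steps: 10. Longest linear sequence: 7 steps (1, 2, 5, 6, 8, 9, 10 from eugenol; equally 3, 4, 5, 6, 8, 9, 10 from oct-7-enoic acid).

**Steps most likely to fail**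

Step 8. The allylpalladium species may be arylated by 12 before the aryne inserts, the new bond may form at the substituted allyl terminus, or the aryne may be consumed by oligomerisation or by protodeboronated material. The fallback sets out from 1, 10 and 12 and comes back at 17; it gives up the aryne and fixes ring B as a preformed aryl bromide. Eugenol 1 would be O-methylated (MeI, K2CO3, acetone) to 4-allyl-1,2-dimethoxybenzene F1. NBS in MeCN should brominate F1 at the one carbon that is para to a methoxy group and ortho to the allyl group, giving 1-allyl-2-bromo-4,5-dimethoxybenzene F2. Cross-metathesis of F2 with 10 under the conditions of step 5 would give 9-(2-bromo-4,5-dimethoxyphenyl)-1-(2,6-dimethoxyphenyl)non-7-en-1-one F3. A Suzuki–Miyaura coupling of F3 with 12 (Pd(OAc)2, SPhos, K3PO4, toluene/H2O, 80 °C) would then give 17.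

Step 5. The statistical product distribution may leave little cross product, and migration of the allyl double bond before metathesis would give chain-shortened homologues that are hard to separate. The fallback sets out from 14 and comes back at 11; it forms the ring A to chain bond by allylic arylation instead of metathesis. Commercial 1-bromo-2,3-dimethoxybenzene would be borylated at its only C–H without an ortho neighbour ([Ir(OMe)(cod)]2, 4,4'-di-tert-butyl-2,2'-bipyridine, B2pin2, THF, 80 °C) to give 2-(3-bromo-4,5-dimethoxyphenyl)-4,4,5,5-tetramethyl-1,3,2-dioxaborolane F4. A palladium-catalysed allyl–aryl coupling of F4 with 14 (Pd(PPh3)4, K2CO3, THF/H2O, rt to 40 °C) would give 11, since the allylic chloride should react with zerovalent palladium far faster than the electron-rich aryl bromide. Steps 1 and 2 would then not be needed, and 14 would serve both chains.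

Step 1. Bromine may add across the allyl double bond or substitute at the benzylic position instead of reacting only on the ring. The fallback sets out from 1 and comes back at 2; it lets the alkene react and then restores it. Eugenol 1 with Br2 (2 equiv, CH2Cl2, 0 °C) should give 2-bromo-4-(2,3-dibromopropyl)-6-methoxyphenol F5 (racemic). Zinc dust in AcOH/EtOH would remove the two vicinal bromines by reductive elimination, leave the aryl bromide, and return 2.

**Further compounds**

F1 | step 8 | 4-allyl-1,2-dimethoxybenzene | C=CCc1ccc(OC)c(OC)c1
F2 | step 8 | 1-allyl-2-bromo-4,5-dimethoxybenzene | C=CCc1cc(OC)c(OC)cc1Br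
F3 | step 8 | 9-(2-bromo-4,5-dimethoxyphenyl)-1-(2,6-dimethoxyphenyl)non-7-en-1-one | COc1cccc(OC)c1C(=O)CCCCCC=CCc1cc(OC)c(OC)cc1Br
F4 | step 5 | 2-(3-bromo-4,5-dimethoxyphenyl)-4,4,5,5-tetramethyl-1,3,2-dioxaborolane | COc1cc(cc(Br)c1OC)B1OC(C)(C)C(C)(C)O1
F5 | step 1 | 2-bromo-4-(2,3-dibromopropyl)-6-methoxyphenol (racemic) | COc1cc(CC(Br)CBr)cc(Br)c1O
A1 | direct plan | 2,4'-bis(benzyloxy)biphenyl-5,2'-dicarbaldehyde | O=Cc1ccc(OCc2ccccc2)c(-c2ccc(OCc3ccccc3)cc2C=O)c1
A2 | direct plan | [8-(2,6-dimethoxyphenyl)-8-oxooctyl]triphenylphosphonium bromide | [Br-].O=C(CCCCCCC[P+](c1ccccc1)(c1ccccc1)c1ccccc1)c1c(OC)cccc1OC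
A3 | direct plan | 9,9'-(2,4'-dihydroxybiphenyl-5,2'-diyl)bis[1-(2,6-dimethoxyphenyl)nonan-1-one] | O=C(CCCCCCCCc1ccc(O)c(-c2ccc(O)cc2CCCCCCCCC(=O)c2c(OC)cccc2OC)c1)c1c(OC)cccc1OC
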